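The numbers in the tables stem from a simulated flask on assumed constants; the scatter is artificial.

- In Wednesday's run one quantity holds steady: intermediate in millimolar, divided by time, reads 0.113 mM h⁻¹ at 6.00 h and 0.112 mM h⁻¹ at 20.0 h, a climb of zero order in the usual term.
- The last two readings lie close: from 30.0 h to 40.0 h the reading of intermediate moves by 0.2 percentage points, less than the scatter of 0.3 points, so a stall is one way to read them, not a proven fact, and the last reading stands for 2.80 mM.
- That last reading divided by the climb gives 1.04 d, the crossing time, at which the steady climb meets the supposed stall.

| flask | solid substrate | remark | time |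
|---|---|---|---|
| Wednesday's | 40 mM | run made earlier |  |
| flask | 20 mM |  | 6.0 d |

Wednesday's run (percent of the solid substrate charged)

| time / h | intermediate / % | target / % |
|---|---|---|
| 6.00 | 1.7 | 0.2 |
| 12.0 | 3.4 | 1.3 |
| 20.0 | 5.6 | 1.6 |
| 25.0 | 6.3 | 2.4 |
| 30.0 | 6.8 | 2.7 |
| 40.0 | 7.0 | 2.8 |

(standard deviation of a reading: 0.3 percentage points)

* time up to 6.0 d at which intermediate stands highest
* the amount of intermediate, in percent of the solid substrate charged, at that time

- given per volume of solution although it is solid: solid substrate
- at the start none of the solid substrate is in solution

- The reckoning offered for this flask assumes that the stall is real and that climb and stall both hold in millimolar, which one charge cannot prove; intermediate then reaches its highest at 1.04 d, with 14.0% of the 20 mM charged.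
- The forecast gives 14.2%, close to that figure, but puts the time at 6 d, later than the crossing, reasoning that intermediate will “stay flat, so the nominal maximum is at the end”.
- The flask gives 12.5% at 1.15 d.

    starting material → intermediate (k = 0.00128 min⁻¹)
    intermediate ⇌ target (K = 0.344, k = 0.0157 min⁻¹)
    intermediate ⇌ isomer of the product (K = 9.92, k = 0.00548 min⁻¹)
    solid substrate ⇌ starting material, rate k4*(cs4 - [starting material]) while solid is left; crystals form when [starting material] > cs4 (solubility = 11.0 mM, k = 0.00282 min⁻¹)
    starting material → decomposition product (k = 5.17 × 10⁻⁶ min⁻¹)

- Against the crossing time of 1.04 d, the flask's peak comes 1.11 times as late, and its height compares with the reckoned 14.0%. Solid substrate stands at 0% at that peak, and intermediate then falls to 8.84% by 6.00 d, while isomer of the product rises to 87.7%. The neighbouring flask has the same charge but is stopped at 2.5 d, 2.40 times the crossing time, so the reckoning places its highest amount before the stop, at 14.0%. That flask reached 12.5% and ends at 9.27%.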